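**Assumption:** the target has no stereocentre and no stereogenic double bond (it is achiral), so there is no enantiomer to control; the route delivers exactly the constitution given.

**Retrosynthetic overview**
1. Target 12 ⇒ N-benzyl succinimide 10: the succinamic acid arm is carried as the cyclic imide and released by hydrolytic ring opening.
2. 10 ⇒ guaiacol 7: O-demethylation unveils the catechol.
3. 7 ⇒ 4-methylphenol 4 + succinimide 5: the benzylic C–N bond is made by the proposed oxidative C–H imidation through para-quinone methide 6.
4. 4 ⇒ creosol 1 + bromine 2: double ring bromination, directed by OH and OMe.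
5. No ring is formed: the benzene ring comes from 1, the imide ring is bought with 5 and opened in the last step.

**Route**

Step 1
Reactants: 1 2-methoxy-4-methylphenol (creosol); 2 bromine
Product: 4 2,3-dibromo-6-methoxy-4-methylphenol, via 2-bromo-6-methoxy-4-methylphenol 3 (not isolated)
Conditions: Br2 (2.05 equiv), AcOH, 0 °C to rt, dark
Reagents that add atoms: bromine (BrBr)
Why: Electrophilic aromatic bromination: the free OH sends the first bromine ortho to itself (para is blocked by methyl) to give 3, and the second enters para to the methoxy group, the only remaining strongly activated site, so the two bromines end up adjacent; no stereocentre is involved.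

Step 2
Reactants: 4 2,3-dibromo-6-methoxy-4-methylphenol; 5 succinimide
Product: 7 1-[(2,3-dibromo-4-hydroxy-5-methoxyphenyl)methyl]pyrrolidine-2,5-dione, via para-quinone methide 6 (not isolated)
Conditions: DDQ (1.05 equiv, added over 2 h), succinimide (5 equiv), MeCN, 0 °C to rt
Reagents that add atoms: succinimide (O=C1CCC(=O)N1)
Why: Proposed new method: dehydrogenative benzylic C–H imidation of a 2,6-disubstituted 4-methylphenol. DDQ removes a hydride equivalent from 4 (charge-transfer complex, then electron/proton/electron transfer eased by the para-OH and ortho-OMe) to give quinone methide 6, whose ortho positions are blocked by Br and OMe so ring coupling is shut down. The unhindered exocyclic CH2 of 6 is a strong 1,6-acceptor, and succinimide (N–H pKa about 9.6), kept in excess while DDQ is dosed slowly, adds through nitrogen under general-acid catalysis by the liberated DDQH2, with rearomatisation as driving force. O-bound adducts (hydroquinone or imidate ethers) can revert to 6 and funnel to the thermodynamically stable N-benzyl imide. The electron-poor imide nitrogen makes the new benzylic C–H far less hydridic than the methyl of 4, which guards against over-oxidation. Closest known reaction types: DDQ dehydrogenation of 2,6-disubstituted 4-alkylphenols to quinone methides trapped by alcohols, and aza-1,6-conjugate addition to pre-formed para-quinone methides; no stereocentre is created.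

Step 3
Reactants: 7 1-[(2,3-dibromo-4-hydroxy-5-methoxyphenyl)methyl]pyrrolidine-2,5-dione; 8 boron tribromide
Product: 10 1-[(2,3-dibromo-4,5-dihydroxyphenyl)methyl]pyrrolidine-2,5-dione, via cyclic bromoborate 9 (not isolated)
Conditions: BBr3 (3 equiv), CH2Cl2, −78 °C to 0 °C; then H2O
Reagents that add atoms: none
Why: Lewis-acid aryl methyl ether cleavage (BBr3 demethylation): the phenol is borylated first, the neighbouring methoxy oxygen then binds boron and bromide removes the methyl by SN2 to give cyclic borate 9, which water hydrolyses to the catechol, while the imide, the benzylic C–N bond and the aryl bromides are inert at or below 0 °C.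

Step 4
Reactants: 10 1-[(2,3-dibromo-4,5-dihydroxyphenyl)methyl]pyrrolidine-2,5-dione; 11 water
Product: 12 4-{[(2,3-dibromo-4,5-dihydroxyphenyl)methyl]amino}-4-oxobutanoic acid
Conditions: LiOH (4 equiv), degassed THF/H2O, 0 °C, Ar; then 1 M HCl to pH 2
Reagents that add atoms: water (O)
Why: Imide hydrolysis (nucleophilic acyl substitution): hydroxide opens one of the two equivalent imide carbonyls far faster than it attacks the resulting open secondary amide, so the reaction stops at the succinamic acid, and oxygen-free conditions at 0 °C protect the catecholate from autoxidation.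

**Compound list**
1 | 2-methoxy-4-methylphenol (creosol) | Cc1ccc(O)c(OC)c1 | starting material
2 | bromine | BrBr | starting material
3 | 2-bromo-6-methoxy-4-methylphenol | Cc1cc(Br)c(O)c(OC)c1 | intermediate
4 | 2,3-dibromo-6-methoxy-4-methylphenol | Cc1cc(OC)c(O)c(Br)c1Br | intermediate
5 | succinimide (pyrrolidine-2,5-dione) | O=C1CCC(=O)N1 | starting material
6 | 2,3-dibromo-6-methoxy-4-methylidenecyclohexa-2,5-dien-1-one (para-quinone methide) | C=C1C=C(OC)C(=O)C(Br)=C1Br | intermediate
7 | 1-[(2,3-dibromo-4-hydroxy-5-methoxyphenyl)methyl]pyrrolidine-2,5-dione | O=C1CCC(=O)N1Cc1cc(OC)c(O)c(Br)c1Br | intermediate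
8 | boron tribromide | BrB(Br)Br | starting material
9 | 1-[(2,6,7-tribromo-1,3,2-benzodioxaborol-5-yl)methyl]pyrrolidine-2,5-dione (cyclic B-bromo catechol borate of 10) | O=C1CCC(=O)N1Cc1cc2OB(Br)Oc2c(Br)c1Br | intermediate
10 | 1-[(2,3-dibromo-4,5-dihydroxyphenyl)methyl]pyrrolidine-2,5-dione | O=C1CCC(=O)N1Cc1cc(O)c(O)c(Br)c1Br | intermediate
11 | water | O | starting material
12 | 4-{[(2,3-dibromo-4,5-dihydroxyphenyl)methyl]amino}-4-oxobutanoic acid (achiral) | O=C(O)CCC(=O)NCc1cc(O)c(O)c(Br)c1Br | target

**Totals**
Total step count: 4. Longest linear sequence: 4 steps (1 → 4 → 7 → 10 → 12).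

**Steps most likely to fail, with fallbacks**

Step 2 (the proposed new C–H imidation). The fleeting quinone methide 6 may oligomerise, be captured by DDQH2, or the product may be oxidised further. The fallback uses only known chemistry; it sets out from 4 and comes back to the route at 7. The phenol of 4 is acetylated (Ac2O, pyridine) to 2,3-dibromo-6-methoxy-4-methylphenyl acetate F1. Wohl–Ziegler bromination (NBS, AIBN, PhCF3, 80 °C) gives 2,3-dibromo-4-(bromomethyl)-6-methoxyphenyl acetate F2. Gabriel-type N-alkylation of succinimide 5 (K2CO3, DMF, rt) gives 2,3-dibromo-4-[(2,5-dioxopyrrolidin-1-yl)methyl]-6-methoxyphenyl acetate F3. Acid-catalysed methanolysis of the aryl acetate (HCl in MeOH, rt) then releases 7.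

Step 1 (one-pot dibromination). Once both ortho positions of the phenol are blocked in 3, bromine may attack ipso at the methyl-bearing carbon (bromodienone, then benzylic bromide) or over-brominate. The fallback replaces the one-pot reaction by a protecting-group-switched stepwise sequence; it sets out from 1 and comes back at 4. Acetylation of 1 (Ac2O, pyridine) gives 2-methoxy-4-methylphenyl acetate F4, in which the methoxy group is the only strong director. Bromine 2 (1.0 equiv, NaOAc, AcOH) then enters para to OMe to give 5-bromo-2-methoxy-4-methylphenyl acetate F5. K2CO3 in MeOH frees 5-bromo-2-methoxy-4-methylphenol F6. A second equivalent of bromine 2 (CH2Cl2, −20 °C) goes to the one free position ortho to OH, where no ipso pathway competes, and gives 4.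

Step 3 (BBr3 demethylation). The strong Lewis acid may ionise the para-oxybenzylic C–N bond or stall at a boron chelate of the imide. The fallback switches from Lewis-acid cleavage to oxidative demethylation; it sets out from 7 and comes back at 10. 2-Iodoxybenzoic acid (IBX, DMF, rt) oxygenates the methoxy-bearing ortho carbon and expels methanol to give the ortho-quinone 1-[(5,6-dibromo-3,4-dioxocyclohexa-1,5-dien-1-yl)methyl]pyrrolidine-2,5-dione F7. This is reduced in the same pot with aqueous Na2S2O4 to catechol 10.

**Further compounds**
F1 | step 2 | 2,3-dibromo-6-methoxy-4-methylphenyl acetate | CC(=O)Oc1c(Br)c(Br)c(C)cc1OC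
F2 | step 2 | 2,3-dibromo-4-(bromomethyl)-6-methoxyphenyl acetate | CC(=O)Oc1c(Br)c(Br)c(CBr)cc1OC
F3 | step 2 | 2,3-dibromo-4-[(2,5-dioxopyrrolidin-1-yl)methyl]-6-methoxyphenyl acetate | CC(=O)Oc1c(Br)c(Br)c(CN2C(=O)CCC2=O)cc1OC
F4 | step 1 | 2-methoxy-4-methylphenyl acetate | CC(=O)Oc1ccc(C)cc1OC
F5 | step 1 | 5-bromo-2-methoxy-4-methylphenyl acetate | CC(=O)Oc1cc(Br)c(C)cc1OC
F6 | step 1 | 5-bromo-2-methoxy-4-methylphenol | Cc1cc(OC)c(O)cc1Br
F7 | step 3 | 1-[(5,6-dibromo-3,4-dioxocyclohexa-1,5-dien-1-yl)methyl]pyrrolidine-2,5-dione | O=C1CCC(=O)N1CC1=CC(=O)C(=O)C(Br)=C1Br
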